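Ring C is grown from an open chain instead of being bought. Its oxygenated carbons C3' and C5' are 1,3-related, like the carbonyls of a polyketide, and C1' carries the stilbene alkene. Ring C is therefore cut at C1'–C6' and C4'–C5' into dimethyl malonate and a dienone. One Michael–Claisen annulation forms both bonds and closes ring C as a 5-alkenylcyclohexane-1,3-dione, whose spared distal alkene is the future (E)-stilbene bond. The precursor is the enantiopure trans-2-aryl-2,3-dihydrobenzofuran core, with both hydroxyls as methoxymethyl ethers, carrying a (3E,5E)-6-arylhexa-3,5-dien-2-one chain at C5 of ring A.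

Key step: step 13

Conventions: ring A is the benzo ring of the dihydrobenzofuran, ring B the 4-oxygenated 3,5-dimethoxyphenyl ring on C2, ring C the resorcinol ring (primed locants, C1' bearing the alkene). In names, "core-5-yl" stands for (2R,3S)-2-[3,5-dimethoxy-4-(methoxymethoxy)phenyl]-7-methoxy-3-[(methoxymethoxy)methyl]-2,3-dihydro-1-benzofuran-5-yl.

Assumption: Rh2(S-PTTL)4 is taken to deliver the 2R product in step 6, the sense expected for o-(benzyloxy)aryl diazoacetates; should the opposite sense be found, the R-configured catalyst is used with no other change.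

Step 1
Reactants: 1 syringaldehyde (4-hydroxy-3,5-dimethoxybenzaldehyde)
Product: 2 3,5-dimethoxy-4-(methoxymethoxy)benzaldehyde
Conditions: MOMCl, i-Pr2NEt, CH2Cl2, 0 °C → rt
Reagents that add atoms: chloromethyl methyl ether, COCCl
Why: Williamson-type O-methoxymethylation of the acidic phenol should proceed cleanly and gives a ring B protecting group that tolerates base, hydride, organolithium and carbenoid chemistry.

Step 2
Reactants: 2 3,5-dimethoxy-4-(methoxymethoxy)benzaldehyde
Product: 3 [3,5-dimethoxy-4-(methoxymethoxy)phenyl]methanol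
Conditions: NaBH4, MeOH, 0 °C
Reagents that add atoms: none
Why: Borohydride reduction of the aryl aldehyde gives the benzylic alcohol and leaves the acetal untouched.

Step 3
Reactants: 4 4-bromo-2-methoxyphenol
Product: 5 4-bromo-2-iodo-6-methoxyphenol
Conditions: NIS (1.05 equiv), TsOH·H2O (10 mol%), MeCN, 0 °C → rt
Reagents that add atoms: N-iodosuccinimide, O=C1CCC(=O)N1I
Why: Electrophilic aromatic iodination should go to the only free position ortho to the hydroxyl, since the para position carries bromine and the other open positions are only meta to the hydroxyl.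

Step 4
Reactants: 5 4-bromo-2-iodo-6-methoxyphenol; 3 [3,5-dimethoxy-4-(methoxymethoxy)phenyl]methanol
Product: 6 5-bromo-2-{[3,5-dimethoxy-4-(methoxymethoxy)phenyl]methoxy}-1-iodo-3-methoxybenzene
Conditions: PPh3, DIAD, THF, 0 °C → rt
Reagents that add atoms: none
Why: Mitsunobu etherification joins the acidic phenol to the primary benzylic alcohol under neutral conditions that endanger neither aryl halide nor the acetal.

Step 5
Reactants: 6 5-bromo-2-{[3,5-dimethoxy-4-(methoxymethoxy)phenyl]methoxy}-1-iodo-3-methoxybenzene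
Product: 7 ethyl 2-(5-bromo-2-{[3,5-dimethoxy-4-(methoxymethoxy)phenyl]methoxy}-3-methoxyphenyl)-2-diazoacetate
Conditions: N2CHCO2Et (1.5 equiv), Pd(PPh3)4 (5 mol%), Ag2CO3 (0.5 equiv), Et3N (1.3 equiv), toluene, rt
Reagents that add atoms: ethyl diazoacetate, CCOC(=O)C=[N+]=[N-]
Why: Palladium-catalysed cross-coupling of an aryl iodide with the C–H bond of a diazoacetate should install the aryldiazoacetate in one step with retention of the diazo group, because zerovalent palladium inserts into C–I but not into C–Br at room temperature.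

Step 6
Reactants: 7 ethyl 2-(5-bromo-2-{[3,5-dimethoxy-4-(methoxymethoxy)phenyl]methoxy}-3-methoxyphenyl)-2-diazoacetate
Product: 8 ethyl (2R,3S)-5-bromo-2-[3,5-dimethoxy-4-(methoxymethoxy)phenyl]-7-methoxy-2,3-dihydro-1-benzofuran-3-carboxylate (cis)
Conditions: Rh2(S-PTTL)4 (dirhodium tetrakis[N-phthaloyl-(S)-tert-leucinate], 1 mol%), toluene, −60 °C
Reagents that add atoms: none
Why: Intramolecular 1,5 C–H insertion of the donor/acceptor rhodium carbenoid into the electron-rich benzylic ether C–H closes the dihydrofuran, the chiral carboxylate ligands selecting one enantiotopic benzylic hydrogen to set C2 as R while the insertion geometry places aryl and ester cis (C3 S).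

Step 7
Reactants: 8 ethyl (2R,3S)-5-bromo-2-[3,5-dimethoxy-4-(methoxymethoxy)phenyl]-7-methoxy-2,3-dihydro-1-benzofuran-3-carboxylate
Product: 9 ethyl (2R,3R)-5-bromo-2-[3,5-dimethoxy-4-(methoxymethoxy)phenyl]-7-methoxy-2,3-dihydro-1-benzofuran-3-carboxylate (trans)
Conditions: NaOEt (0.3 equiv), EtOH, rt
Reagents that add atoms: none
Why: Base-mediated epimerisation through the ester enolate should move the C3 ester into the thermodynamically preferred trans position, while C2 carries no acidic hydrogen and keeps its configuration.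

Step 8
Reactants: 9 ethyl (2R,3R)-5-bromo-2-[3,5-dimethoxy-4-(methoxymethoxy)phenyl]-7-methoxy-2,3-dihydro-1-benzofuran-3-carboxylate
Product: 10 [(2R,3S)-5-bromo-2-[3,5-dimethoxy-4-(methoxymethoxy)phenyl]-7-methoxy-2,3-dihydro-1-benzofuran-3-yl]methanol (trans)
Conditions: LiBH4, THF, 0 °C → rt
Reagents that add atoms: none
Why: Borohydride reduction of the ester to the primary alcohol spares the aryl bromide and the acetal, and the C3 descriptor becomes S only through the change in substituent priority.

Step 9
Reactants: 10 [(2R,3S)-5-bromo-2-[3,5-dimethoxy-4-(methoxymethoxy)phenyl]-7-methoxy-2,3-dihydro-1-benzofuran-3-yl]methanol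
Product: 11 (2R,3S)-5-bromo-2-[3,5-dimethoxy-4-(methoxymethoxy)phenyl]-7-methoxy-3-[(methoxymethoxy)methyl]-2,3-dihydro-1-benzofuran (core-5-yl bromide)
Conditions: MOMCl, i-Pr2NEt, CH2Cl2, 0 °C → rt
Reagents that add atoms: chloromethyl methyl ether, COCCl
Why: O-Methoxymethylation of the primary alcohol removes the last acidic proton before the organolithium step and lets both protecting groups fall in one final operation.

Step 10
Reactants: 11 core-5-yl bromide
Product: 13 core-5-carbaldehyde, (2R,3S)-2-[3,5-dimethoxy-4-(methoxymethoxy)phenyl]-7-methoxy-3-[(methoxymethoxy)methyl]-2,3-dihydro-1-benzofuran-5-carbaldehyde, via aryllithium 12 (not isolated)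
Conditions: n-BuLi (1.1 equiv), THF, −78 °C; DMF, −78 → 0 °C; H2O
Reagents that add atoms: N,N-dimethylformamide, CN(C)C=O
Why: Bromine–lithium exchange at −78 °C outruns any deprotonation of the ethers, and the aryllithium is formylated by DMF (Bouveault-type formylation) on aqueous work-up.

Step 11
Reactants: 13 core-5-carbaldehyde
Product: 14 (2E)-3-(core-5-yl)prop-2-enal
Conditions: Ph3P=CHCHO (1.2 equiv), toluene, 80 °C
Reagents that add atoms: (triphenylphosphoranylidene)acetaldehyde, O=CC=P(c1ccccc1)(c1ccccc1)c1ccccc1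
Why: Wittig olefination with the stabilised formylmethylene ylide should give the (E)-enal, the E geometry following from reversible oxaphosphetane formation with stabilised ylides.

Step 12
Reactants: 14 (2E)-3-(core-5-yl)prop-2-enal
Product: 15 (3E,5E)-6-(core-5-yl)hexa-3,5-dien-2-one
Conditions: Ph3P=CHC(O)CH3 (1.5 equiv), toluene, 90 °C
Reagents that add atoms: 1-(triphenylphosphoranylidene)propan-2-one, CC(=O)C=P(c1ccccc1)(c1ccccc1)c1ccccc1
Why: A second Wittig olefination with the stabilised acetonyl ylide extends the enal to the (3E,5E)-dienone with the E selectivity typical of stabilised ylides and without base that could touch the core.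

Step 13
Reactants: 15 (3E,5E)-6-(core-5-yl)hexa-3,5-dien-2-one; 16 dimethyl malonate
Product: 18 methyl 2,4-dioxo-6-[(E)-2-(core-5-yl)ethenyl]cyclohexane-1-carboxylate (largely enolised, mixture of ring diastereomers), via Michael adduct 17 (not isolated)
Conditions: NaOMe (2.0 equiv), MeOH/THF, 65 °C; then AcOH, H2O, 0 °C (pH 5)
Reagents that add atoms: none
Why: Methoxide generates the malonate anion, which adds reversibly in 1,4 fashion to C4 of the dienone (bond C1'–C6'), and the small equilibrium amount of the methyl ketone enolate of adduct 17 then acylates one malonate ester (bond C4'–C5') with loss of methoxide. The closest known reaction type is the Michael–Claisen (dimedone-type) annulation of enones and of 6-arylhexa-3,5-dien-2-ones with malonates to 5-substituted cyclohexane-1,3-diones. Ring C closes in a 6-(enolendo)-exo-trig mode, the favoured mode for an enolate carbon attacking an exocyclic ester carbonyl. Two sp3 stereocentres appear, C1' formed without control by the remote core and C6' freely epimerisable, and neither matters because both become sp2 after decarboxylation and aromatisation, while C2 and C3 of the core carry no acidic hydrogen and stay untouched. The step needs 1,4 in preference to 1,6 addition: the δ-carbon is deactivated by the para-oxygen O1 of ring A, and only the 1,4-adduct places the methyl ketone so that a six-membered Claisen closure can follow (the 1,6-adduct would require an eight-membered ring). The closure is made irreversible by deprotonation of the vinylogous acid 18 to its sodium enolate, which drains the reversible Michael equilibria and leaves the styryl alkene in its (E) form.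

Step 14
Reactants: 18 methyl 2,4-dioxo-6-[(E)-2-(core-5-yl)ethenyl]cyclohexane-1-carboxylate
Product: 20 5-[(E)-2-(core-5-yl)ethenyl]cyclohexane-1,3-dione, via keto acid 19 (not isolated)
Conditions: 2 M aq. NaOH, MeOH, 65 °C; then 1 M H3PO4 to pH 4, 50 °C
Reagents that add atoms: none
Why: Saponification of the vinylogous β-keto ester and decarboxylation of the resulting β-keto acid through the usual cyclic transition state should occur on mild acidification, the pH being held at 4 so that both acetals survive.

Step 15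
Reactants: 20 5-[(E)-2-(core-5-yl)ethenyl]cyclohexane-1,3-dione
Product: 21 5-[(E)-2-(core-5-yl)ethenyl]benzene-1,3-diol
Conditions: I2 (20 mol%), DMSO, 80 °C
Reagents that add atoms: none
Why: Iodine-catalysed dehydrogenation (α-iodination of the enolised dione, loss of HI, tautomerisation, with DMSO reoxidising HI to I2) should aromatise ring C to the resorcinol, driven by the gain of aromaticity.

Step 16
Reactants: 21 5-[(E)-2-(core-5-yl)ethenyl]benzene-1,3-diol
Product: 22 Gnetucleistol F, 5-[(E)-2-[(2R,3S)-2-(4-hydroxy-3,5-dimethoxyphenyl)-3-(hydroxymethyl)-7-methoxy-2,3-dihydro-1-benzofuran-5-yl]ethenyl]benzene-1,3-diol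
Conditions: HCl (about 1 M) in MeOH, 40 °C
Reagents that add atoms: none
Why: Acid-catalysed acetal exchange with methanol cleaves both methoxymethyl ethers as dimethoxymethane, the solvent trapping the methoxymethyl cation before it can alkylate the resorcinol, and the trans arrangement at C2/C3 is the thermodynamic one and should not be disturbed.

Compound list
1 | syringaldehyde | COc1cc(C=O)cc(OC)c1O | starting material
2 | 3,5-dimethoxy-4-(methoxymethoxy)benzaldehyde | COCOc1c(OC)cc(C=O)cc1OC | intermediate
3 | [3,5-dimethoxy-4-(methoxymethoxy)phenyl]methanol | COCOc1c(OC)cc(CO)cc1OC | intermediate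
4 | 4-bromo-2-methoxyphenol | COc1cc(Br)ccc1O | starting material
5 | 4-bromo-2-iodo-6-methoxyphenol | COc1cc(Br)cc(I)c1O | intermediate
6 | 5-bromo-2-{[3,5-dimethoxy-4-(methoxymethoxy)phenyl]methoxy}-1-iodo-3-methoxybenzene | COCOc1c(OC)cc(COc2c(I)cc(Br)cc2OC)cc1OC | intermediate
7 | ethyl 2-(5-bromo-2-{[3,5-dimethoxy-4-(methoxymethoxy)phenyl]methoxy}-3-methoxyphenyl)-2-diazoacetate | CCOC(=O)C(=[N+]=[N-])c1cc(Br)cc(OC)c1OCc1cc(OC)c(OCOC)c(OC)c1 | intermediate
8 | ethyl (2R,3S)-5-bromo-2-[3,5-dimethoxy-4-(methoxymethoxy)phenyl]-7-methoxy-2,3-dihydro-1-benzofuran-3-carboxylate (cis) | COc1cc([C@@H]2Oc3c(OC)cc(Br)cc3[C@@H]2C(=O)OCC)cc(OC)c1OCOC | intermediate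
9 | ethyl (2R,3R)-5-bromo-2-[3,5-dimethoxy-4-(methoxymethoxy)phenyl]-7-methoxy-2,3-dihydro-1-benzofuran-3-carboxylate (trans) | COc1cc([C@@H]2Oc3c(OC)cc(Br)cc3[C@H]2C(=O)OCC)cc(OC)c1OCOC | intermediate
10 | [(2R,3S)-5-bromo-2-[3,5-dimethoxy-4-(methoxymethoxy)phenyl]-7-methoxy-2,3-dihydro-1-benzofuran-3-yl]methanol | COc1cc([C@@H]2Oc3c(OC)cc(Br)cc3[C@H]2CO)cc(OC)c1OCOC | intermediate
11 | (2R,3S)-5-bromo-2-[3,5-dimethoxy-4-(methoxymethoxy)phenyl]-7-methoxy-3-[(methoxymethoxy)methyl]-2,3-dihydro-1-benzofuran | COc1cc([C@@H]2Oc3c(OC)cc(Br)cc3[C@H]2COCOC)cc(OC)c1OCOC | intermediate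
12 | core-5-yllithium (aryllithium from 11) | COc1cc([C@@H]2Oc3c(OC)cc([Li])cc3[C@H]2COCOC)cc(OC)c1OCOC | intermediate (not isolated)
13 | (2R,3S)-2-[3,5-dimethoxy-4-(methoxymethoxy)phenyl]-7-methoxy-3-[(methoxymethoxy)methyl]-2,3-dihydro-1-benzofuran-5-carbaldehyde | COc1cc([C@@H]2Oc3c(OC)cc(C=O)cc3[C@H]2COCOC)cc(OC)c1OCOC | intermediate
14 | (2E)-3-(core-5-yl)prop-2-enal | COc1cc([C@@H]2Oc3c(OC)cc(/C=C/C=O)cc3[C@H]2COCOC)cc(OC)c1OCOC | intermediate
15 | (3E,5E)-6-(core-5-yl)hexa-3,5-dien-2-one | COc1cc([C@@H]2Oc3c(OC)cc(/C=C/C=C/C(C)=O)cc3[C@H]2COCOC)cc(OC)c1OCOC | intermediate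
16 | dimethyl malonate | COC(=O)CC(=O)OC | starting material
17 | dimethyl 2-[(1E)-1-(core-5-yl)-5-oxohex-1-en-3-yl]propanedioate (Michael adduct) | COc1cc([C@@H]2Oc3c(OC)cc(/C=C/C(CC(C)=O)C(C(=O)OC)C(=O)OC)cc3[C@H]2COCOC)cc(OC)c1OCOC | intermediate (not isolated)
18 | methyl 2,4-dioxo-6-[(E)-2-(core-5-yl)ethenyl]cyclohexane-1-carboxylate | COc1cc([C@@H]2Oc3c(OC)cc(/C=C/C4CC(=O)CC(=O)C4C(=O)OC)cc3[C@H]2COCOC)cc(OC)c1OCOC | intermediate
19 | 2,4-dioxo-6-[(E)-2-(core-5-yl)ethenyl]cyclohexane-1-carboxylic acid | COc1cc([C@@H]2Oc3c(OC)cc(/C=C/C4CC(=O)CC(=O)C4C(=O)O)cc3[C@H]2COCOC)cc(OC)c1OCOC | intermediate (not isolated)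
20 | 5-[(E)-2-(core-5-yl)ethenyl]cyclohexane-1,3-dione | COc1cc([C@@H]2Oc3c(OC)cc(/C=C/C4CC(=O)CC(=O)C4)cc3[C@H]2COCOC)cc(OC)c1OCOC | intermediate
21 | 5-[(E)-2-(core-5-yl)ethenyl]benzene-1,3-diol | COc1cc([C@@H]2Oc3c(OC)cc(/C=C/c4cc(O)cc(O)c4)cc3[C@H]2COCOC)cc(OC)c1OCOC | intermediate
22 | Gnetucleistol F | COc1cc([C@@H]2Oc3c(OC)cc(/C=C/c4cc(O)cc(O)c4)cc3[C@H]2CO)cc(OC)c1O | target

Total step count: 16
Longest linear sequence: 15 steps (syringaldehyde 1 to 22 through steps 1, 2 and 4–16)

Steps most likely to fail

1. Step 13 (key step). The malonate may add at the δ-carbon instead of the β-carbon, the dienone may be consumed by methoxide (conjugate addition of methoxide or retro-aldol fragmentation), or the open-chain adduct may stall before the Claisen closure. Fallback: ring C is bought instead of built, setting out from aldehyde 13. Commercial 3,5-dihydroxybenzyl alcohol is methoxymethylated on both phenols (MOMCl, K2CO3, acetone) to [3,5-bis(methoxymethoxy)phenyl]methanol F1. An Appel reaction (CBr4, PPh3, CH2Cl2, 0 °C) converts this into 1-(bromomethyl)-3,5-bis(methoxymethoxy)benzene F2, and a Michaelis–Arbuzov reaction (P(OEt)3, 130 °C) gives diethyl {[3,5-bis(methoxymethoxy)phenyl]methyl}phosphonate F3. Horner–Wadsworth–Emmons olefination of 13 with the anion of F3 (NaH, THF, 0 °C to rt) should give the (E)-stilbene tetrakis(methoxymethyl) ether F4. Dilute HCl in MeOH at 40 °C then removes all four acetals, so the fallback returns to the route at the target 22.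

2. Step 15. Iodine may attack the styryl alkene or the electron-rich rings A, B and C, oxidation may go past the resorcinol, or HI may strip the acetals before aromatisation is complete. Fallback: setting out from dione 20, silylation (Me3SiOTf, Et3N, CH2Cl2, 0 °C) gives the 1,3-bis(trimethylsilyloxy)-5-[(E)-2-(core-5-yl)ethenyl]cyclohexa-1,3-diene F5. Saegusa–Ito oxidation with Pd(OAc)2 (1.1 equiv, MeCN, rt) dehydrogenates through a palladium enolate and β-hydride elimination instead of an α-iodo ketone. Work-up with K2CO3 in MeOH removes the silyl groups and returns to the route at 21.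

3. Step 5. Oxidative addition and C–H palladation at the hindered ortho-alkoxy aryl iodide may be slow, so that the diazoacetate is lost to carbene dimerisation or palladium-carbene side reactions before coupling. Fallback: setting out from iodide 6, CuI/L-proline-catalysed arylation of ethyl acetoacetate (Cs2CO3, DMSO, 50 then 80 °C) gives ethyl 2-(5-bromo-2-{[3,5-dimethoxy-4-(methoxymethoxy)phenyl]methoxy}-3-methoxyphenyl)-3-oxobutanoate F6. This loses its acetyl group in the same flask by retro-Claisen cleavage to ethyl 2-(5-bromo-2-{[3,5-dimethoxy-4-(methoxymethoxy)phenyl]methoxy}-3-methoxyphenyl)acetate F7. Regitz diazo transfer (4-acetamidobenzenesulfonyl azide, DBU, MeCN, 0 °C to rt) then returns to the route at 7.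

Further compounds
F1 | step 13 | [3,5-bis(methoxymethoxy)phenyl]methanol | COCOc1cc(CO)cc(OCOC)c1
F2 | step 13 | 1-(bromomethyl)-3,5-bis(methoxymethoxy)benzene | COCOc1cc(CBr)cc(OCOC)c1
F3 | step 13 | diethyl {[3,5-bis(methoxymethoxy)phenyl]methyl}phosphonate | CCOP(=O)(Cc1cc(OCOC)cc(OCOC)c1)OCC
F4 | step 13 | 1-[(E)-2-(core-5-yl)ethenyl]-3,5-bis(methoxymethoxy)benzene | COc1cc([C@@H]2Oc3c(OC)cc(/C=C/c4cc(OCOC)cc(OCOC)c4)cc3[C@H]2COCOC)cc(OC)c1OCOC
F5 | step 15 | 1,3-bis(trimethylsilyloxy)-5-[(E)-2-(core-5-yl)ethenyl]cyclohexa-1,3-diene | COc1cc([C@@H]2Oc3c(OC)cc(/C=C/C4CC(O[Si](C)(C)C)=CC(O[Si](C)(C)C)=C4)cc3[C@H]2COCOC)cc(OC)c1OCOC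
F6 | step 5 | ethyl 2-(5-bromo-2-{[3,5-dimethoxy-4-(methoxymethoxy)phenyl]methoxy}-3-methoxyphenyl)-3-oxobutanoate | CCOC(=O)C(C(C)=O)c1cc(Br)cc(OC)c1OCc1cc(OC)c(OCOC)c(OC)c1
F7 | step 5 | ethyl 2-(5-bromo-2-{[3,5-dimethoxy-4-(methoxymethoxy)phenyl]methoxy}-3-methoxyphenyl)acetate | CCOC(=O)Cc1cc(Br)cc(OC)c1OCc1cc(OC)c(OCOC)c(OC)c1
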